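**Plan**
- Two bonds of the target are cut: the diaryl ether bond O–C6 and the C2'–OH bond. Ring A carries C1 OMe, C2 Br, C4 Br and C6 ether O; ring B carries C1' ether O, C2' OH, C3' Br, C5' Br and C6' OMe.
- The hydroxylated C2' is the direct neighbour of the ether carbon C1'. C2' can therefore first carry an iodine that holds ring A as an iodonium, passes it to the oxygen on C1', and is afterwards replaced by OH.
- Forward: ring A is prepared as aryliodine diacetate 4 from 2,4-dibromophenol (steps 1–3) and ring B as phenol 8 from 3,5-dibromosalicylaldehyde (steps 4–5).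
- The two are joined through iodine (step 6), the aryl group moves from iodine to oxygen (step 7), and iodine is exchanged for hydroxyl (step 8).
- No ring is formed and the target has no stereocentre, so no stereocontrol is required; all four bromines arrive with the starting materials.

Key step: step 7

Remark: compound 9 is written as the inner salt (iodonium phenolate) and is assumed to be handled cold and carried on without purification.

Step 1
Reactants: 1 2,4-dibromophenol
Product: 2 2,4-dibromo-6-iodophenol
Conditions: NIS, TsOH·H2O (cat.), MeCN, rt
Reagents that add atoms: N-iodosuccinimide, O=C1CCC(=O)N1I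
Why: Electrophilic aromatic iodination of a phenol whose para and one ortho position are blocked by bromine, so iodine can enter only at C6.

Step 2
Reactants: 2 2,4-dibromo-6-iodophenol
Product: 3 1,5-dibromo-3-iodo-2-methoxybenzene
Conditions: MeI, K2CO3, acetone, reflux
Reagents that add atoms: iodomethane, CI
Why: Williamson O-methylation of an acidic trihalophenol, which is readily deprotonated and alkylated despite its two ortho halogens.

Step 3
Reactants: 3 1,5-dibromo-3-iodo-2-methoxybenzene
Product: 4 1-(diacetoxyiodo)-3,5-dibromo-2-methoxybenzene
Conditions: mCPBA, AcOH, 50 °C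
Reagents that add atoms: acetic acid, CC(=O)O
Why: Peracid oxidation of an aryl iodide in acetic acid gives the aryliodine diacetate (monovalent to trivalent iodine), a standard preparation that tolerates aryl bromides and an ortho methoxy group.

Step 4
Reactants: 5 3,5-dibromosalicylaldehyde
Product: 6 3,5-dibromo-2-methoxybenzaldehyde
Conditions: MeI, K2CO3, DMF, rt
Reagents that add atoms: iodomethane, CI
Why: Williamson O-methylation of the acidic salicylaldehyde hydroxyl in a dipolar aprotic solvent, which overcomes the flanking bromine and formyl groups.

Step 5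
Reactants: 6 3,5-dibromo-2-methoxybenzaldehyde
Product: 8 3,5-dibromo-2-methoxyphenol, via 3,5-dibromo-2-methoxyphenyl formate 7 (not isolated)
Conditions: mCPBA, CH2Cl2, 40 °C; then Et3N, MeOH, rt
Reagents that add atoms: meta-chloroperoxybenzoic acid, OOC(=O)c1cccc(Cl)c1
Why: Baeyer–Villiger (Dakin-type) oxidation in which the ortho-methoxy aryl group migrates in preference to hydride in the Criegee intermediate, followed by base-catalysed methanolysis of the aryl formate.

Step 6
Reactants: 4 1-(diacetoxyiodo)-3,5-dibromo-2-methoxybenzene; 8 3,5-dibromo-2-methoxyphenol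
Product: 9 3,5-dibromo-2-[(3,5-dibromo-2-methoxyphenyl)iodonio]-6-methoxyphenolate
Conditions: KOH, MeOH, −10 to 0 °C (8 deprotonated first, then 4 added; solid collected cold)
Reagents that add atoms: none
Why: Condensation of a phenolate with an aryliodine diacetate in basic methanol to an iodonium phenolate (electrophilic substitution at the phenolate ortho carbon by trivalent iodine) is established for phenols carrying electron-withdrawing groups; here iodine can bond only to the open ortho carbon C2', because the para carbon C4' is wedged between two bromines, while KOH turns the diacetate into the less oxidising dimethoxide and the low temperature holds back methanol addition at C6' that would lead to a quinone monoketal.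

Step 7
Reactants: 9 3,5-dibromo-2-[(3,5-dibromo-2-methoxyphenyl)iodonio]-6-methoxyphenolate
Product: 10 1,5-dibromo-3-(3,5-dibromo-2-methoxyphenoxy)-2-iodo-4-methoxybenzene
Conditions: MeCN, 80 °C, N2, dark
Reagents that add atoms: none
Why: On warming, the phenolate oxygen on C1' adds to the iodine-bound C6 of ring A through a five-membered cyclic transition state (O–C1'–C2'–I–C6) of Meisenheimer type; the C6–I bond breaks and iodine drops from the trivalent to the monovalent state while staying on C2'. The closest known reaction type is the thermal 1,4 aryl shift (a Smiles-type ligand coupling at iodine) of 2-(aryliodonio)phenolates to 2-iodophenyl aryl ethers. No ring is closed, since the cyclic array exists only in the transition state, and no stereocentre is created. The step needs O-arylation to win over loss of the aryl iodide (carbene-type decay) and over intermolecular aryl transfer; the intramolecular geometry, the two bromines that make C6 electron-poor and the ortho methoxy group on ring A that favours ligand coupling should secure this. Only ring A can migrate, because the other iodine-bound carbon belongs to the phenolate ring itself. The crowded oxygen, flanked by C6'–OMe and C2'–I, is reached because the aryl group is delivered from within the molecule.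

Step 8
Reactants: 10 1,5-dibromo-3-(3,5-dibromo-2-methoxyphenoxy)-2-iodo-4-methoxybenzene
Product: 13 4,6-dibromo-2-(3,5-dibromo-2-methoxyphenoxy)-3-methoxyphenol, via arylmagnesium chloride 11 (not isolated), via dimethyl arylboronate 12 (not isolated)
Conditions: iPrMgCl·LiCl, THF, −40 °C; B(OMe)3, −40 to 0 °C; then AcOH, 30% H2O2, 0 °C to rt; dilute HCl work-up
Reagents that add atoms: hydrogen peroxide, OO (isopropylmagnesium chloride–lithium chloride, CC(C)[Mg]Cl.[Li+].[Cl-], and trimethyl borate, COB(OC)OC, leave atoms only in 11 and 12)
Why: Iodine–magnesium exchange is far faster at C–I than at C–Br at low temperature and is accelerated by the flanking oxygen and bromine, and the resulting aryl Grignard is converted to the phenol by borate trapping and peroxide-induced boron-to-oxygen aryl shift (Hawthorne-type phenol synthesis).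

**Compound list**
1 | 2,4-dibromophenol | Oc1ccc(Br)cc1Br | starting material
2 | 2,4-dibromo-6-iodophenol | Oc1c(I)cc(Br)cc1Br | intermediate
3 | 1,5-dibromo-3-iodo-2-methoxybenzene | COc1c(I)cc(Br)cc1Br | intermediate
4 | 1-(diacetoxyiodo)-3,5-dibromo-2-methoxybenzene | COc1c(Br)cc(Br)cc1I(OC(C)=O)OC(C)=O | intermediate
5 | 3,5-dibromosalicylaldehyde (3,5-dibromo-2-hydroxybenzaldehyde) | O=Cc1cc(Br)cc(Br)c1O | starting material
6 | 3,5-dibromo-2-methoxybenzaldehyde | COc1c(Br)cc(Br)cc1C=O | intermediate
7 | 3,5-dibromo-2-methoxyphenyl formate | COc1c(Br)cc(Br)cc1OC=O | intermediate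
8 | 3,5-dibromo-2-methoxyphenol | COc1c(Br)cc(Br)cc1O | intermediate
9 | 3,5-dibromo-2-[(3,5-dibromo-2-methoxyphenyl)iodonio]-6-methoxyphenolate | COc1c([O-])c([I+]c2cc(Br)cc(Br)c2OC)c(Br)cc1Br | intermediate
10 | 1,5-dibromo-3-(3,5-dibromo-2-methoxyphenoxy)-2-iodo-4-methoxybenzene | COc1c(Br)cc(Br)cc1Oc1c(I)c(Br)cc(Br)c1OC | intermediate
11 | [4,6-dibromo-2-(3,5-dibromo-2-methoxyphenoxy)-3-methoxyphenyl]magnesium chloride | COc1c(Br)cc(Br)cc1Oc1c([Mg]Cl)c(Br)cc(Br)c1OC | intermediate
12 | dimethyl [4,6-dibromo-2-(3,5-dibromo-2-methoxyphenoxy)-3-methoxyphenyl]boronate | COc1c(Br)cc(Br)cc1Oc1c(B(OC)OC)c(Br)cc(Br)c1OC | intermediate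
13 | 4,6-dibromo-2-(3,5-dibromo-2-methoxyphenoxy)-3-methoxyphenol | COc1c(Br)cc(Br)cc1Oc1c(O)c(Br)cc(Br)c1OC | target

**Step count and risks**
Total step count: 8. Longest linear sequence: 6 (steps 1, 2, 3, 6, 7, 8).

Steps most likely to fail:

Step 6. The phenolate may be consumed by dearomatising oxidation (methanol addition at the methoxy-bearing carbon of an oxygen-bound iodane) faster than the carbon–iodine bond forms, or the iodane may attack the para carbon. In that case the iodine bridge would be built from the ring B side with the phenol masked. Setting out from 8, ortho-iodination (NIS, cat. TsOH, MeCN) would give 3,5-dibromo-2-iodo-6-methoxyphenol F1, and acetylation (Ac2O, pyridine) would give 3,5-dibromo-2-iodo-6-methoxyphenyl acetate F2. One-pot oxidation and arylation of F2 with commercial 2,4-dibromoanisole (mCPBA, TfOH, CH2Cl2, 0 °C to rt) would follow; this arene offers only the open carbon ortho to its methoxy group to the electrophile. The product would be (2-acetoxy-4,6-dibromo-3-methoxyphenyl)(3,5-dibromo-2-methoxyphenyl)iodonium trifluoromethanesulfonate F3. Methanolysis of the acetate with K2CO3 in MeOH at 0 °C would release the inner salt, and the route is rejoined at 9.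

Step 7. The zwitterion may fragment by expulsion of the aryl iodide, or transfer its aryl group between molecules, faster than the intramolecular shift to oxygen. The ether bond would then be made by nucleophilic aromatic substitution with the roles of the rings reversed, since phenol 8 is also the phenol of ring A. Setting out from 8, reaction (K2CO3, DMF, 90 °C) with 4,6-dibromo-2-fluoro-3-methoxybenzaldehyde F4 would be used; F4 would come from twofold bromination (NBS, H2SO4) of commercial 2-fluoro-3-methoxybenzaldehyde at the carbons para and ortho to its methoxy group. The formyl group activates the fluoride and sits on the carbon that must become hydroxylated. The product, 4,6-dibromo-2-(3,5-dibromo-2-methoxyphenoxy)-3-methoxybenzaldehyde F5, would undergo Baeyer–Villiger oxidation (mCPBA, CH2Cl2) to 4,6-dibromo-2-(3,5-dibromo-2-methoxyphenoxy)-3-methoxyphenyl formate F6. Methanolysis (Et3N, MeOH) would then give the target, so this path rejoins the route at 13.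

Step 8. Borylation at the doubly ortho-substituted carbon may be slow, so that the arylmagnesium is protonated, and the hindered arylboron intermediate may undergo protodeboronation before it is oxidised. The boron relay would then be replaced by direct electrophilic oxygenation. Setting out from the arylmagnesium chloride 11, addition of bis(trimethylsilyl) peroxide (THF, −40 °C to 0 °C) would give [4,6-dibromo-2-(3,5-dibromo-2-methoxyphenoxy)-3-methoxyphenoxy]trimethylsilane F7, whose silyl group is removed in the dilute HCl work-up, rejoining the route at 13.

**Further compounds**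
F1 | step 6 | 3,5-dibromo-2-iodo-6-methoxyphenol | COc1c(O)c(I)c(Br)cc1Br
F2 | step 6 | 3,5-dibromo-2-iodo-6-methoxyphenyl acetate | COc1c(OC(C)=O)c(I)c(Br)cc1Br
F3 | step 6 | (2-acetoxy-4,6-dibromo-3-methoxyphenyl)(3,5-dibromo-2-methoxyphenyl)iodonium trifluoromethanesulfonate | COc1c(OC(C)=O)c([I+]c2cc(Br)cc(Br)c2OC)c(Br)cc1Br.[O-]S(=O)(=O)C(F)(F)F
F4 | step 7 | 4,6-dibromo-2-fluoro-3-methoxybenzaldehyde | COc1c(F)c(C=O)c(Br)cc1Br
F5 | step 7 | 4,6-dibromo-2-(3,5-dibromo-2-methoxyphenoxy)-3-methoxybenzaldehyde | COc1c(Br)cc(Br)cc1Oc1c(C=O)c(Br)cc(Br)c1OC
F6 | step 7 | 4,6-dibromo-2-(3,5-dibromo-2-methoxyphenoxy)-3-methoxyphenyl formate | COc1c(Br)cc(Br)cc1Oc1c(OC=O)c(Br)cc(Br)c1OC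
F7 | step 8 | [4,6-dibromo-2-(3,5-dibromo-2-methoxyphenoxy)-3-methoxyphenoxy]trimethylsilane | COc1c(Br)cc(Br)cc1Oc1c(O[Si](C)(C)C)c(Br)cc(Br)c1OC
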